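**Retrosynthetic overview**
1. The route rests on the δ-lactone C2–O4–C5–C7–C8–C9, whose ring oxygen O4 lies between the gem-dimethyl carbon C2 and the carbonyl C5. It is made by Baeyer–Villiger oxygen insertion into a spiro 2,2-dimethylcyclopentanone (ring A), and the C7=C8 alkene follows by selenoxide elimination.
2. The cage (bicyclo[2.2.2]octane with bridgeheads C14 and C25, plus the five-membered ring C12–C21–C20–C18–C25) comes from an aromatic Claisen/intramolecular Diels–Alder cascade of an allyl phthalide ether; the allyl group is then cut down to the C19 methyl.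
3. The arene and the rings A/B fragment are joined at C18–C20 by Negishi coupling of a bromophthalide (from methyl 2,4-dihydroxy-3,6-dimethylbenzoate) with a primary iodide.
4. In the fragment, C9 is set by CBS reduction and Ireland–Claisen chirality transfer, ring A is closed by rhodium hydroacylation, and C22 and C21 are set by directed epoxidation and palladium/formate hydrogenolysis.
5. Ring order: ring B (bought), ring A, the phthalide γ-lactone on the arene, the three cage rings in one step, and last the δ-lactone by ring expansion.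

Key step: step 27

Remark: atom labels C1–O32 follow the atom order of the target SMILES; selenide 39 is carried on as its C7 epimers.

Step 1
Reactants: 1 3-ethoxy-2-methylcyclohex-2-en-1-one
Product: 3 2-methyl-3-vinylcyclohex-2-en-1-one, via Grignard adduct 2 (not isolated)
Conditions: CH2=CHMgBr, THF, 0 °C; then 1 M HCl
Reagents that add atoms: vinylmagnesium bromide C=C[Mg]Br
Why: Stork–Danheiser sequence: 1,2-addition to the vinylogous ester carbonyl and acid hydrolysis of the enol ether with loss of ethanol transpose the enone and give the cross-conjugated dienone.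

Step 2
Reactants: 3 2-methyl-3-vinylcyclohex-2-en-1-one
Product: 4 (S)-2-methyl-3-vinylcyclohex-2-en-1-ol
Conditions: (R)-2-methyl-CBS-oxazaborolidine (10 mol %), catecholborane, toluene, −78 °C
Reagents that add atoms: none
Why: Corey–Bakshi–Shibata reduction: the catalyst-bound borane delivers hydride to one carbonyl face with the 2-methylalkenyl arm as the large group, which should give the (S) allylic alcohol that later fixes C9.

Step 3
Reactants: 4 (S)-2-methyl-3-vinylcyclohex-2-en-1-ol
Product: 5 (S)-2-methyl-3-vinylcyclohex-2-en-1-yl 2-methylpropanoate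
Conditions: isobutyryl chloride, pyridine, DMAP (cat.), CH2Cl2, 0 °C
Reagents that add atoms: isobutyryl chloride CC(C)C(Cl)=O
Why: Acylation of a secondary allylic alcohol under nucleophilic catalysis; the stereocentre is not touched.

Step 4
Reactants: 5 (S)-2-methyl-3-vinylcyclohex-2-en-1-yl 2-methylpropanoate
Product: 8 2-methyl-2-(2-methyl-1-vinylcyclohex-2-en-1-yl)propanoic acid, via silyl ketene acetal 6 (not isolated), via trimethylsilyl ester 7 (not isolated)
Conditions: LDA, THF, −78 °C; Me3SiCl, −78 to 65 °C; then 1 M HCl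
Reagents that add atoms: none
Why: Ireland–Claisen rearrangement: the silyl ketene acetal shifts suprafacially across the ring alkene, so the C9–C2 bond forms on the face that carried the ester oxygen and the quaternary centre C9 is set by 1,3-chirality transfer from the carbinol carbon.

Step 5
Reactants: 8 2-methyl-2-(2-methyl-1-vinylcyclohex-2-en-1-yl)propanoic acid
Product: 9 2-methyl-2-(2-methyl-1-vinylcyclohex-2-en-1-yl)propan-1-ol
Conditions: LiAlH4, THF, 0 °C to reflux
Reagents that add atoms: none
Why: Hydride reduction of the acid to the neopentyl alcohol; C9 is untouched.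

Step 6
Reactants: 9 2-methyl-2-(2-methyl-1-vinylcyclohex-2-en-1-yl)propan-1-ol
Product: 10 2-methyl-2-(2-methyl-1-vinylcyclohex-2-en-1-yl)propanal
Conditions: Dess–Martin periodinane, NaHCO3, CH2Cl2, 0 °C to rt
Reagents that add atoms: none
Why: Dess–Martin oxidation stops at the non-enolisable aldehyde.

Step 7
Reactants: 10 2-methyl-2-(2-methyl-1-vinylcyclohex-2-en-1-yl)propanal
Product: 11 1,1,6-trimethylspiro[4.5]dec-6-en-2-one (rings A and B; spiro carbon C9)
Conditions: [Rh(dppe)]ClO4 (5 mol %, dppe = 1,2-bis(diphenylphosphino)ethane), CH2Cl2, rt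
Reagents that add atoms: none
Why: Rhodium-catalysed intramolecular hydroacylation of a 4-pentenal by cationic monovalent rhodium: C–H oxidative addition and anti-Markovnikov insertion of the vinyl group form C5–C7 and close ring A as the cyclopentanone, while the trisubstituted ring alkene should not compete.

Step 8
Reactants: 11 1,1,6-trimethylspiro[4.5]dec-6-en-2-one
Product: 12 ethylene ketal of 11 (1,3-dioxolane at C5)
Conditions: ethylene glycol, p-TsOH (cat.), benzene, reflux (Dean–Stark)
Reagents that add atoms: ethylene glycol OCCO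
Why: Acid-catalysed ketalisation masks the ring A ketone for the carbonyl chemistry that follows.

Step 9
Reactants: 12 ethylene ketal of 11
Product: 13 ketal enone (C12 ketone; C21=C22)
Conditions: Rh2(cap)4 (dirhodium tetracaprolactamate, 1 mol %), t-BuOOH, K2CO3, CH2Cl2, rt
Reagents that add atoms: tert-butyl hydroperoxide CC(C)(C)OO
Why: Rhodium-catalysed allylic oxidation by tert-butylperoxy radicals converts the only secondary allylic methylene (C12) into the conjugated ketone.

Step 10
Reactants: 13 ketal enone
Product: 15 2-bromo enone (Br on C21), via dibromo ketone 14 (not isolated)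
Conditions: Br2, CH2Cl2, 0 °C; then Et3N
Reagents that add atoms: bromine BrBr
Why: Bromine addition across the enone and base-induced loss of HBr (addition–elimination) give the α-bromo enone, as is usual for 3-methylcyclohexenones.

Step 11
Reactants: 15 2-bromo enone
Product: 16 2-(hydroxymethyl) enone (C20 on C21)
Conditions: Bu3SnCH2OH, Pd(PPh3)4 (5 mol %), 1,4-dioxane, 100 °C
Reagents that add atoms: (tributylstannyl)methanol CCCC[Sn](CCCC)(CCCC)CO
Why: Stille coupling of the activated alkenyl bromide with the hydroxymethyl stannane puts C20 on C21.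

Step 12
Reactants: 16 2-(hydroxymethyl) enone
Product: 17 dienyl alcohol (C12 methylidene; C21=C22)
Conditions: Ph3PCH3Br, KOtBu (3 equiv), THF, 0 °C to reflux
Reagents that add atoms: methylenetriphenylphosphorane C=P(c1ccccc1)(c1ccccc1)c1ccccc1
Why: Wittig methylenation of the enone carbonyl (excess ylide covers the free hydroxyl) gives the s-trans diene that holds the exocyclic C12=C13 alkene.

Step 13
Reactants: 17 dienyl alcohol
Product: 18 vinyl epoxide (C21–C22 oxirane anti to C2)
Conditions: VO(acac)2 (3 mol %), t-BuOOH, CH2Cl2, 0 °C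
Reagents that add atoms: tert-butyl hydroperoxide CC(C)(C)OO
Why: Hydroxyl-directed vanadium-catalysed epoxidation acts only on the allylic alcohol alkene C21=C22, and oxygen should enter from the face opposite the C2 gem-dimethyl arm on the neighbouring spiro carbon C9, which sets C22.

Step 14
Reactants: 18 vinyl epoxide
Product: 19 diol (C12 methylidene; C21–H; C20 and C22 hydroxyls)
Conditions: Pd2(dba)3·CHCl3 (2.5 mol %), PBu3, HCO2H, Et3N, 1,4-dioxane, rt
Reagents that add atoms: none
Why: Palladium-catalysed formate hydrogenolysis of an alkenyl oxirane (Tsuji–Trost-type π-allyl chemistry): zerovalent palladium opens C21–O with inversion and hydride passes from the metal to the more substituted terminus C21, so H21 ends anti to the C22 oxygen and the C12=C13 alkene is terminal.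

Step 15
Reactants: 19 diol
Product: 20 primary iodide (C20–I)
Conditions: I2, PPh3, imidazole, CH2Cl2, 0 to 40 °C
Reagents that add atoms: iodine II
Why: Appel-type iodination converts only the primary alcohol, since the tertiary alcohol is too hindered to form the oxyphosphonium ion.

Step 16
Reactants: 20 primary iodide
Product: 21 triethylsilyl ether of 20 (O24–SiEt3)
Conditions: Et3SiOTf, 2,6-lutidine, CH2Cl2, −78 to 0 °C
Reagents that add atoms: triethylsilyl triflate CC[Si](CC)(CC)OS(=O)(=O)C(F)(F)F
Why: Silyl triflate silylation protects the tertiary alcohol for the organozinc chemistry.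

Step 17
Reactants: 22 methyl 2,4-dihydroxy-3,6-dimethylbenzoate
Product: 23 methyl 2,4-bis(tert-butyldimethylsilyloxy)-3,6-dimethylbenzoate
Conditions: t-BuMe2SiOTf, Et3N, CH2Cl2, 0 °C to rt
Reagents that add atoms: tert-butyldimethylsilyl triflate CC(C)(C)[Si](C)(C)OS(=O)(=O)C(F)(F)F
Why: Silylation of both phenols (the hydrogen-bonded one needs the triflate) readies the arene for strong base.

Step 18
Reactants: 23 methyl 2,4-bis(tert-butyldimethylsilyloxy)-3,6-dimethylbenzoate
Product: 25 5,7-bis(tert-butyldimethylsilyloxy)-6-methylisobenzofuran-1(3H)-one, via benzylic alcohol 24 (not isolated)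
Conditions: LDA, THF, −78 °C; then 3-phenyl-2-(phenylsulfonyl)oxaziridine, −78 to 0 °C
Reagents that add atoms: 3-phenyl-2-(phenylsulfonyl)oxaziridine O=S(=O)(c1ccccc1)N1OC1c1ccccc1
Why: Lateral lithiation of the ortho-toluate (only the methyl ortho to the ester is acidified), oxygenation with the Davis oxaziridine and lactonisation of the benzylic alkoxide onto the ester give the phthalide that carries C26.

Step 19
Reactants: 25 5,7-bis(tert-butyldimethylsilyloxy)-6-methylisobenzofuran-1(3H)-one
Product: 26 4-bromo-5,7-bis(tert-butyldimethylsilyloxy)-6-methylisobenzofuran-1(3H)-one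
Conditions: NBS, DMF, 0 °C to rt, dark
Reagents that add atoms: N-bromosuccinimide O=C1CCC(=O)N1Br
Why: Electrophilic aromatic bromination at the only free ring position, which is ortho and para to the two silyloxy groups.

Step 20
Reactants: 21 triethylsilyl ether of 20; 26 4-bromo-5,7-bis(tert-butyldimethylsilyloxy)-6-methylisobenzofuran-1(3H)-one
Product: 28 coupled phthalide (arene carbon bonded to C20; three silyl ethers), via alkylzinc iodide 27 (not isolated)
Conditions: Zn dust, LiCl, THF, 40 °C; then 26, Pd(OAc)2 (5 mol %), SPhos, THF, 60 °C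
Reagents that add atoms: none
Why: Negishi coupling: zinc insertion into the primary iodide and palladium-catalysed cross-coupling with the hindered aryl bromide (dialkylbiarylphosphine ligand) form the C18–C20 bond without touching C21.

Step 21
Reactants: 28 coupled phthalide
Product: 30 5-O-allyl ether (free 7-hydroxyl and C22 hydroxyl), via triol 29 (not isolated)
Conditions: Bu4NF, THF, 0 °C to rt; AcOH quench; then K2CO3, allyl bromide (1.05 equiv), acetone, 50 °C
Reagents that add atoms: allyl bromide C=CCBr
Why: Fluoride removes the three silyl groups, and Williamson etherification then takes place only at the more acidic phenol para to the lactone carbonyl, since the other phenol is hydrogen-bonded to that carbonyl.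

Step 22
Reactants: 30 5-O-allyl ether
Product: 33 cage keto lactone (C18 allyl; C31 ketone), via ortho-dienone 31 (not isolated), via enol cycloadduct 32 (not isolated)
Conditions: 1,2-dichlorobenzene (degassed), BHT, 180 °C, sealed tube
Reagents that add atoms: none
Why: Aromatic Claisen rearrangement moves the allyl group reversibly from O17 onto the ring carbons, and only the C18 dienone whose tether matches the fixed C21 centre can close by intramolecular Diels–Alder reaction (fused mode, bonds C12–C25 and C13–C14, five-membered ring C18–C20–C21–C12–C25), so C18, C25, C14 and C12 follow from C21, and the enol then settles as the β-keto lactone with C30–H turned toward ring B.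

Step 23
Reactants: 33 cage keto lactone
Product: 34 C31 alcohol (C18 allyl)
Conditions: NaBH4, MeOH/THF, −40 to 0 °C
Reagents that add atoms: none
Why: Borohydride reduces only the C31 ketone (C16 lies between two quaternary carbons), and hydride should come from the face of the C12–C13 bridge, away from the fused lactone carbon C28, to give the alcohol cis to C28.

Step 24
Reactants: 34 C31 alcohol
Product: 35 aldehyde (C18–CH2–CHO)
Conditions: O3, CH2Cl2/MeOH, −78 °C; then Me2S
Reagents that add atoms: ozone [O-][O+]=O
Why: Ozonolysis of the only alkene left, with reductive work-up, gives the aldehyde.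

Step 25
Reactants: 35 aldehyde
Product: 36 ethylene ketal of the precursor (C19 methyl)
Conditions: RhCl(PPh3)3 (1.1 equiv), toluene, 110 °C
Reagents that add atoms: none
Why: Tsuji–Wilkinson decarbonylation: acyl–rhodium formation, CO extrusion and reductive elimination turn CH2–CHO into the C19 methyl, and the neopentyl alkylrhodium has no β-hydrogen to lose.

Step 26
Reactants: 36 ethylene ketal of the precursor
Product: 37 spiro 2,2-dimethylcyclopentanone precursor
Conditions: PPTS, acetone/H2O (10:1), 50 °C
Reagents that add atoms: water O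
Why: Mild acid hydrolysis of the dioxolane frees the ring A ketone without ionising the tertiary alcohol.

Step 27
Reactants: 37 spiro 2,2-dimethylcyclopentanone precursor
Product: 38 7,8-dihydro target (saturated δ-lactone)
Conditions: CF3CO3H (from (CF3CO)2O and urea·H2O2), Na2HPO4, CH2Cl2, 0 °C
Reagents that add atoms: trifluoroperacetic acid OOC(=O)C(F)(F)F
Why: Baeyer–Villiger oxidation: the peracid adds to the C5 carbonyl from the open C7 side to give the tetrahedral peroxy (Criegee) adduct, which collapses with 1,2-shift of C2 from C5 to the proximal peroxide oxygen and loss of trifluoroacetate, forming the C2–O4 bond. The closest known reaction type is the peracid ring expansion of 2,2-disubstituted cyclopentanones to δ-lactones with migration of the more substituted α-carbon. The six-membered lactone C2–O4–C5–C7–C8–C9 arises by one-atom ring expansion of the five-membered ketone (concerted shift with the C2–C5 bond antiperiplanar to the O–O bond) and not by a cyclisation. No stereocentre is created; C2 carries two methyl groups, and migration with retention leaves C9 and every other centre untouched. The step needs migration of C2 rather than C7 and reaction at C5 rather than C16: the tertiary C2 has the higher migratory aptitude, and C16 lies between the quaternary carbons C14 and C18 inside the bicyclo[2.2.2]octane, where the peracid should not add. The phosphate buffer should keep the two alcohols from being acylated or ionised, and no alkene is present to be epoxidised.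

Step 28
Reactants: 38 7,8-dihydro target
Product: 39 C7 phenylselenide of 38
Conditions: LDA (3.3 equiv), THF, −78 °C; then PhSeBr, −78 °C
Reagents that add atoms: phenylselenenyl bromide Br[Se]c1ccccc1
Why: Two equivalents of base are spent on the hydroxyls and the third forms the kinetic lithium enolate of the δ-lactone at C7 (C16 has no α-hydrogen and C30–H sits next to an alkoxide), which is selenenylated.

Step 29
Reactants: 39 C7 phenylselenide of 38
Product: 41 target, via selenoxide 40 (not isolated)
Conditions: H2O2 (30%), pyridine, CH2Cl2, 0 °C to rt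
Reagents that add atoms: none
Why: Oxidation to the selenoxide and syn-elimination toward C8, which holds the only β-hydrogens, give the C7=C8 alkene.

**Compound list**
1 | 3-ethoxy-2-methylcyclohex-2-en-1-one | CCOC1=C(C)C(=O)CCC1 | starting material
2 | 3-ethoxy-2-methyl-1-vinylcyclohex-2-en-1-ol (Grignard adduct; racemic; not isolated) | CCOC1=C(C)C(O)(C=C)CCC1 | intermediate
3 | 2-methyl-3-vinylcyclohex-2-en-1-one | C=CC1=C(C)C(=O)CCC1 | intermediate
4 | (S)-2-methyl-3-vinylcyclohex-2-en-1-ol | O[C@H]1CCCC(C=C)=C1C | intermediate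
5 | (S)-2-methyl-3-vinylcyclohex-2-en-1-yl 2-methylpropanoate | CC(C)C(=O)O[C@H]1CCCC(C=C)=C1C | intermediate
6 | O-trimethylsilyl ketene acetal of 5 (not isolated) | CC(C)=C(O[Si](C)(C)C)O[C@H]1CCCC(C=C)=C1C | intermediate
7 | trimethylsilyl ester of 8 (not isolated) | C=C[C@]1(C(C)(C)C(=O)O[Si](C)(C)C)C(C)=CCCC1 | intermediate
8 | 2-methyl-2-(2-methyl-1-vinylcyclohex-2-en-1-yl)propanoic acid; the quaternary ring carbon is C9 in its final configuration | C=C[C@]1(C(C)(C)C(=O)O)C(C)=CCCC1 | intermediate
9 | 2-methyl-2-(2-methyl-1-vinylcyclohex-2-en-1-yl)propan-1-ol | C=C[C@]1(C(C)(C)CO)C(C)=CCCC1 | intermediate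
10 | 2-methyl-2-(2-methyl-1-vinylcyclohex-2-en-1-yl)propanal | C=C[C@]1(C(C)(C)C=O)C(C)=CCCC1 | intermediate
11 | 1,1,6-trimethylspiro[4.5]dec-6-en-2-one (ring A ketone C5; spiro C9; ring B alkene C21=C22) | CC1(C)C(=O)CC[C@]12CCCC=C2C | intermediate
12 | ethylene ketal of 11 (dioxolane at C5) | CC1(C)C2(CC[C@]13CCCC=C3C)OCCO2 | intermediate
13 | ketal enone (C12 ketone; C21=C22 with methyl on C22) | CC1(C)C2(CC[C@]13CCC(=O)C=C3C)OCCO2 | intermediate
14 | dibromo ketone (Br on C21 and C22; not isolated) | CC1(C)C2(CC[C@]13CCC(=O)C(Br)C3(C)Br)OCCO2 | intermediate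
15 | 2-bromo enone (Br on C21) | CC1(C)C2(CC[C@]13CCC(=O)C(Br)=C3C)OCCO2 | intermediate
16 | 2-(hydroxymethyl) enone (C20 on C21) | CC1(C)C2(CC[C@]13CCC(=O)C(CO)=C3C)OCCO2 | intermediate
17 | dienyl alcohol (C12 methylidene; C21=C22; C20 hydroxymethyl) | CC1(C)C2(CC[C@]13CCC(=C)C(CO)=C3C)OCCO2 | intermediate
18 | vinyl epoxide (C21–C22 oxirane on the face opposite C2; C12 methylidene; C20 hydroxymethyl) | CC1(C)C2(CC[C@]13CCC(=C)[C@@]4(CO)O[C@@]34C)OCCO2 | intermediate
19 | diol (C12 methylidene; C21–H anti to O24; C20 primary alcohol; C22 tertiary alcohol) | CC1(C)C2(CC[C@]13CCC(=C)[C@@H](CO)[C@@]3(C)O)OCCO2 | intermediate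
20 | primary iodide of 19 (C20–I) | CC1(C)C2(CC[C@]13CCC(=C)[C@@H](CI)[C@@]3(C)O)OCCO2 | intermediate
21 | triethylsilyl ether of 20 (O24–SiEt3) | CC1(C)C2(CC[C@]13CCC(=C)[C@@H](CI)[C@@]3(C)O[Si](CC)(CC)CC)OCCO2 | intermediate
22 | methyl 2,4-dihydroxy-3,6-dimethylbenzoate | COC(=O)c1c(C)cc(O)c(C)c1O | starting material
23 | methyl 2,4-bis(tert-butyldimethylsilyloxy)-3,6-dimethylbenzoate | COC(=O)c1c(C)cc(O[Si](C)(C)C(C)(C)C)c(C)c1O[Si](C)(C)C(C)(C)C | intermediate
24 | methyl 2,4-bis(tert-butyldimethylsilyloxy)-6-(hydroxymethyl)-3-methylbenzoate (not isolated) | COC(=O)c1c(CO)cc(O[Si](C)(C)C(C)(C)C)c(C)c1O[Si](C)(C)C(C)(C)C | intermediate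
25 | 5,7-bis(tert-butyldimethylsilyloxy)-6-methylisobenzofuran-1(3H)-one | O=C1OCc2cc(O[Si](C)(C)C(C)(C)C)c(C)c(O[Si](C)(C)C(C)(C)C)c12 | intermediate
26 | 4-bromo-5,7-bis(tert-butyldimethylsilyloxy)-6-methylisobenzofuran-1(3H)-one | O=C1OCc2c(Br)c(O[Si](C)(C)C(C)(C)C)c(C)c(O[Si](C)(C)C(C)(C)C)c12 | intermediate
27 | alkylzinc iodide from 21 (C20–ZnI; not isolated) | CC1(C)C2(CC[C@]13CCC(=C)[C@@H](C[Zn]I)[C@@]3(C)O[Si](CC)(CC)CC)OCCO2 | intermediate
28 | coupled phthalide (phthalide C4 = C18 bonded to C20; two aryl TBS ethers; O24–SiEt3) | CC1(C)C2(CC[C@]13CCC(=C)[C@@H](Cc4c(O[Si](C)(C)C(C)(C)C)c(C)c(O[Si](C)(C)C(C)(C)C)c5C(=O)OCc45)[C@@]3(C)O[Si](CC)(CC)CC)OCCO2 | intermediate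
29 | triol (5,7-dihydroxy-6-methylphthalide bonded through C20; free C22–OH; not isolated) | CC1(C)C2(CC[C@]13CCC(=C)[C@@H](Cc4c(O)c(C)c(O)c5C(=O)OCc45)[C@@]3(C)O)OCCO2 | intermediate
30 | 5-O-allyl ether of 29 (allyl on O17) | CC1(C)C2(CC[C@]13CCC(=C)[C@@H](Cc4c(OCC=C)c(C)c(O)c5C(=O)OCc45)[C@@]3(C)O)OCCO2 | intermediate
31 | ortho-dienone (allyl on C18; C16 ketone; C14=C31 enol; C25=C30 butenolide; not isolated) | CC1(C)C2(CC[C@]13CCC(=C)[C@@H](C[C@@]4(CC=C)C(=O)C(C)=C(O)C5=C4COC5=O)[C@@]3(C)O)OCCO2 | intermediate
32 | enol cycloadduct (C30=C31–OH; not isolated) | CC1(C)C5(OCCO5)CC[C@]12CC[C@]13C[C@]4(C)C(=O)[C@](CC=C)(C[C@H]1[C@@]2(C)O)[C@]31COC(=O)C1=C4O | intermediate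
33 | cage keto lactone (C18 allyl; C31 ketone; C30–H; ring A ketal) | CC1(C)C5(OCCO5)CC[C@]12CC[C@]13C[C@]4(C)C(=O)[C@](CC=C)(C[C@H]1[C@@]2(C)O)[C@]31COC(=O)[C@H]1C4=O | intermediate
34 | C31 alcohol of 33 (hydroxyl cis to C28) | CC1(C)C5(OCCO5)CC[C@]12CC[C@]13C[C@]4(C)C(=O)[C@](CC=C)(C[C@H]1[C@@]2(C)O)[C@]31COC(=O)[C@H]1[C@H]4O | intermediate
35 | aldehyde (C18–CH2–CHO) | CC1(C)C5(OCCO5)CC[C@]12CC[C@]13C[C@]4(C)C(=O)[C@](CC=O)(C[C@H]1[C@@]2(C)O)[C@]31COC(=O)[C@H]1[C@H]4O | intermediate
36 | ethylene ketal of precursor 37 (C19 methyl) | CC1(C)C5(OCCO5)CC[C@]12CC[C@]13C[C@]4(C)C(=O)[C@](C)(C[C@H]1[C@@]2(C)O)[C@]31COC(=O)[C@H]1[C@H]4O | intermediate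
37 | spiro 2,2-dimethylcyclopentanone precursor | CC1(C)C(=O)CC[C@]12CC[C@]13C[C@]4(C)C(=O)[C@](C)(C[C@H]1[C@@]2(C)O)[C@]31COC(=O)[C@H]1[C@H]4O | intermediate
38 | 7,8-dihydro target (saturated δ-lactone) | CC1(C)OC(=O)CC[C@]12CC[C@]13C[C@]4(C)C(=O)[C@](C)(C[C@H]1[C@@]2(C)O)[C@]31COC(=O)[C@H]1[C@H]4O | intermediate
39 | C7 phenylselenide of 38 (both C7 epimers) | CC1(C)OC(=O)C([Se]c5ccccc5)C[C@]12CC[C@]13C[C@]4(C)C(=O)[C@](C)(C[C@H]1[C@@]2(C)O)[C@]31COC(=O)[C@H]1[C@H]4O | intermediate
40 | selenoxide of 39 (not isolated) | CC1(C)OC(=O)C([Se](=O)c5ccccc5)C[C@]12CC[C@]13C[C@]4(C)C(=O)[C@](C)(C[C@H]1[C@@]2(C)O)[C@]31COC(=O)[C@H]1[C@H]4O | intermediate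
41 | CNP0360620.2 | CC1(C)OC(=O)C=C[C@]12CC[C@]13C[C@]4(C)C(=O)[C@](C)(C[C@H]1[C@@]2(C)O)[C@]31COC(=O)[C@H]1[C@H]4O | target

**Step count**
Total: 29 steps. Longest linear sequence: 26 steps (steps 1–16 and 20–29); the arene branch (steps 17–19) joins at step 20.

**Steps most likely to fail**

Step 22. The Claisen shift may not feed the C18 dienone fast enough at a temperature the material survives. The allyl group itself may add across the dienone, or the para-dienone may build up. C30 may also settle with the lactone turned toward ring B. The fallback sets out from triol 29, isolated after the fluoride stage of step 21. Deprotonation with LiHMDS and C-methylation with iodomethane (toluene/THF, −78 to 0 °C) should give the methyl dienone F1 as both C18 epimers. Heating in toluene at 110 °C should let only the epimer that matches C21 close to the C19-methyl keto lactone F2. Reduction with NaBH4 as in step 23 then gives 36, where the route is rejoined. This gives up the self-correcting allyl shift and at best half of the dienone can cyclise, but it saves steps 24 and 25.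

Step 27. The peracid or traces of anhydride may acylate the two alcohols, the β-hydroxy ketone may cleave by retro-aldol reaction, or oxidation may be slow at the hindered spiro ketone. The fallback sets out from 37. Silylation of both hydroxyls (Me3SiOTf, 2,6-lutidine) gives the bis(trimethylsilyl) ether F3. Buffered m-CPBA (NaHCO3, CH2Cl2) gives the bis(trimethylsilyl) lactone F4 by the same C2 migration. HF·pyridine then returns 38.

Step 28. Under three equivalents of amide base, the C22 alkoxide may attack the δ-lactone carbonyl (acyl transfer from O4 to O24), the C31 alkoxide may trigger retro-aldol cleavage of C14–C31, or C30 may be deprotonated. The fallback sets out from 38 and avoids strong base and selenium. Soft enolisation with Me3SiOTf and Et3N silylates both alcohols and gives the ketene silyl acetal F5. Saegusa–Ito oxidation with Pd(OAc)2 in MeCN gives the bis(trimethylsilyl) ether of the target F6. HF·pyridine then gives 41 directly, so step 29 is not needed.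

**Further compounds**
F1 | step 22 | methyl dienone (C18 methyl; C16 ketone; C14=C31 enol; C25=C30 butenolide; matched C18 epimer shown) | CC1(C)C2(CC[C@]13CCC(=C)[C@@H](C[C@@]4(C)C(=O)C(C)=C(O)C5=C4COC5=O)[C@@]3(C)O)OCCO2
F2 | step 22 | C19-methyl keto lactone (C31 ketone; ring A ketal) | CC1(C)C5(OCCO5)CC[C@]12CC[C@]13C[C@]4(C)C(=O)[C@](C)(C[C@H]1[C@@]2(C)O)[C@]31COC(=O)[C@H]1C4=O
F3 | step 27 | bis(trimethylsilyl) ether of 37 (O24 and O32 silylated) | CC1(C)C(=O)CC[C@]12CC[C@]13C[C@]4(C)C(=O)[C@](C)(C[C@H]1[C@@]2(C)O[Si](C)(C)C)[C@]31COC(=O)[C@H]1[C@H]4O[Si](C)(C)C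
F4 | step 27 | bis(trimethylsilyl) ether of 38 | CC1(C)OC(=O)CC[C@]12CC[C@]13C[C@]4(C)C(=O)[C@](C)(C[C@H]1[C@@]2(C)O[Si](C)(C)C)[C@]31COC(=O)[C@H]1[C@H]4O[Si](C)(C)C
F5 | step 28 | ketene silyl acetal of the δ-lactone (C5=C7) with O24 and O32 silylated | CC1(C)OC(O[Si](C)(C)C)=CC[C@]12CC[C@]13C[C@]4(C)C(=O)[C@](C)(C[C@H]1[C@@]2(C)O[Si](C)(C)C)[C@]31COC(=O)[C@H]1[C@H]4O[Si](C)(C)C
F6 | step 28 | bis(trimethylsilyl) ether of the target | CC1(C)OC(=O)C=C[C@]12CC[C@]13C[C@]4(C)C(=O)[C@](C)(C[C@H]1[C@@]2(C)O[Si](C)(C)C)[C@]31COC(=O)[C@H]1[C@H]4O[Si](C)(C)C
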